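**Retrosynthetic overview**
- Feature: the dihydropyran ring is O1, C2 (CH3), C3 (CH2OH), C4 (CH2CO2R, R = hydroxytyrosyl), C5 (CO2Me), C6 (H). Its O1–C2–C3–CH2OH segment is the reduced form of what results when a C6 enol oxygen adds to C2 of a 2-ethylidene aldehyde, and enol and enal both hang on C4.
- Target ⇒ (aryl silyl ethers on, C3 CH2OH back to CHO) C3-formyl dihydropyran ⇒ (cut O1–C2) open enol-enal with C4 as its only stereocentre. C2 and C3 follow from C4 by equilibration.
- Open enol-enal ⇒ its enal acetal ⇒ (arm ester C–O bond, Mitsunobu) enol acid + bis-silylated hydroxytyrosol. Enol acid ⇒ (C5–C6, Claisen formylation) half-ester, whose carboxylate keeps the arm CH2 out of the enolisation.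
- Half-ester ⇒ 4-alkenyl δ-lactone ⇒ (C3–C4, rhodium/(R)-BINAP 1,4-addition, sets C4) crotonaldehyde-derived 2-boryl acetal + 5,6-dihydro-2H-pyran-2-one. C6 is added only after C4, because an acceptor already bearing a C6 alkoxymethylene group is a 5-alkoxy-2,4-dienoate that offers C6 as a rival electrophilic site.
- Ring order: the purchased lactone ring is only a carrier and is opened again. The dihydropyran is the one ring built, in the key step. The arene is bought.

Key step: step 12

Assumption: the facial sense of step 4 is taken from the usual behaviour of BINAP–rhodium catalysts with six-membered cyclic acceptors ((S)-ligand gives the (S)-4-substituted product when the new group ranks highest), and all 2-formyl esters are drawn as E-enols although they equilibrate with the chelated Z-enol and the aldehyde tautomer.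

**Step 1**
Reactants: 1 (E)-crotonaldehyde
Product: 3 (Z)-2-bromobut-2-enal, via 2,3-dibromobutanal 2 (not isolated)
Conditions: Br2 (1.0 equiv), CH2Cl2, 0 °C; then Et3N (1.1 equiv), 0 °C to rt
Reagents that add atoms: bromine, BrBr
Why: Electrophilic bromination of the alkene followed by E1cB-type dehydrobromination, in which Et3N removes the acidic C2–H, the C3 bromide leaves, and the more stable Z isomer (CH3 trans to CHO) results.

**Step 2**
Reactants: 3 (Z)-2-bromobut-2-enal
Product: 4 (Z)-2-bromo-1,1-diethoxybut-2-ene
Conditions: HC(OEt)3 (1.3 equiv), EtOH, p-TsOH·H2O (1 mol %), rt; K2CO3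
Reagents that add atoms: triethyl orthoformate, CCOC(OCC)OCC
Why: Acid-catalysed acetalisation with the orthoester as water scavenger masks the aldehyde against the organolithium and enolate chemistry to come and leaves the alkene geometry untouched.

**Step 3**
Reactants: 4 (Z)-2-bromo-1,1-diethoxybut-2-ene
Product: 6 2-[(E)-1,1-diethoxybut-2-en-2-yl]-4,4,5,5-tetramethyl-1,3,2-dioxaborolane, via alkenyllithium 5 (not isolated)
Conditions: n-BuLi (1.05 equiv), THF, −78 °C; i-PrOBpin (1.2 equiv), −78 °C to rt; aq NH4Cl
Reagents that add atoms: 2-isopropoxy-4,4,5,5-tetramethyl-1,3,2-dioxaborolane, CC(C)OB1OC(C)(C)C(C)(C)O1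
Why: Bromine–lithium exchange followed by electrophilic borylation, in which the alkenyllithium is configurationally stable at −78 °C and is trapped with retention, so CH3 stays cis to the carbon–metal bond, the geometry that later becomes the E-ethylidene enal.

**Step 4**
Reactants: 6 2-[(E)-1,1-diethoxybut-2-en-2-yl]-4,4,5,5-tetramethyl-1,3,2-dioxaborolane (1.5 equiv); 7 5,6-dihydro-2H-pyran-2-one
Product: 8 (4R)-4-[(E)-1,1-diethoxybut-2-en-2-yl]oxan-2-one
Conditions: [RhCl(C2H4)2]2 (2.5 mol %), (R)-BINAP (5.5 mol %), KOH (0.5 equiv, aq), 1,4-dioxane/H2O 10:1, 50 °C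
Reagents that add atoms: none
Why: Hayashi–Miyaura reaction (rhodium-catalysed asymmetric 1,4-addition of an alkenylboron reagent to an α,β-unsaturated lactone), in which the alkenyl group passes from boron to the hydroxorhodium–BINAP complex with retention of geometry, the ring-locked enoate inserts through the face left open by the (R)-ligand and sets C4 in the spatial arrangement the target needs (R here, S once C5 is sp2), water protonates the rhodium enolate, and the basic medium spares the acetal.

**Step 5**
Reactants: 8 (4R)-4-[(E)-1,1-diethoxybut-2-en-2-yl]oxan-2-one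
Product: 9 methyl (3R)-3-[(E)-1,1-diethoxybut-2-en-2-yl]-5-hydroxypentanoate
Conditions: NaOMe (0.1 equiv), MeOH, 0 °C to rt; AcOH (0.1 equiv); evaporation below 25 °C, used crude
Reagents that add atoms: methanol, CO
Why: Base-catalysed transesterification (lactone methanolysis), in which the δ-lactone opens to the hydroxy ester in methanol as solvent, the acetal is stable to methoxide, C4 has no acidic hydrogen, and neutralising the base before evaporation keeps the ring from closing again.

**Step 6**
Reactants: 9 methyl (3R)-3-[(E)-1,1-diethoxybut-2-en-2-yl]-5-hydroxypentanoate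
Product: 11 (3R)-3-[(E)-1,1-diethoxybut-2-en-2-yl]-5-methoxy-5-oxopentanoic acid, via aldehyde ester 10 (not isolated)
Conditions: TEMPO (7 mol %), NaOCl (2 mol %), NaClO2 (2 equiv), MeCN/sodium phosphate buffer pH 6.7, 35 °C; Na2SO3; extraction at pH 4, 0 °C
Reagents that add atoms: sodium chlorite, [Na+].[O-]Cl=O
Why: TEMPO-catalysed alcohol oxidation coupled in the same flask with a Pinnick-type chlorite oxidation, in which the near-neutral buffer spares the acetal, hypochlorite is only catalytic so the trisubstituted alkene should not be chlorinated, C4 is untouched, and the two arms on C4 become a methyl ester and a free acid that later steps can tell apart.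

**Step 7**
Reactants: 11 (3R)-3-[(E)-1,1-diethoxybut-2-en-2-yl]-5-methoxy-5-oxopentanoic acid
Product: 13 (3S,4E)-3-[(E)-1,1-diethoxybut-2-en-2-yl]-4-(hydroxymethylidene)-5-methoxy-5-oxopentanoic acid, via dilithium enolate carboxylate 12 (not isolated)
Conditions: LiN(i-Pr)2 (2.3 equiv), THF, −78 °C; HCO2Me (5 equiv), −78 to −20 °C; AcOH, then pH 4 buffer, 0 °C
Reagents that add atoms: methyl formate, COC=O
Why: Crossed Claisen condensation (ester formylation), in which the first equivalent of base makes the carboxylate, whose α-CH2 is then far less acidic than that of the methyl ester, so the second equivalent enolises only C5 and methyl formate places C6 there, while C5 ends as an sp2 enol carbon (no new stereocentre) and C4, β to the enolate and without a leaving group, is not touched.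

**Step 8**
Reactants: 14 hydroxytyrosol
Product: 15 tris-TBS ether of hydroxytyrosol
Conditions: TBSCl (3.5 equiv), imidazole (7 equiv), DMF, rt
Reagents that add atoms: tert-butyldimethylsilyl chloride, CC(C)(C)[Si](C)(C)Cl
Why: Imidazole-promoted silyl ether formation, run to exhaustion so that the three hydroxyl groups need not be told apart at this stage.

**Step 9**
Reactants: 15 tris-TBS ether of hydroxytyrosol
Product: 16 2-[3,4-bis(tert-butyldimethylsilyloxy)phenyl]ethanol
Conditions: CSA (10 mol %), MeOH/CH2Cl2 1:1, 0 °C; Et3N
Reagents that add atoms: none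
Why: Acid-catalysed solvolysis of a silyl ether, in which the primary alkyl silyl ether is protonated and methanolysed much faster than the aryl silyl ethers, whose oxygen lone pairs are delocalised into the ring, so only the side-chain alcohol is freed.

**Step 10**
Reactants: 13 (3S,4E)-3-[(E)-1,1-diethoxybut-2-en-2-yl]-4-(hydroxymethylidene)-5-methoxy-5-oxopentanoic acid; 16 2-[3,4-bis(tert-butyldimethylsilyloxy)phenyl]ethanol (1.0 equiv)
Product: 17 5-{2-[3,4-bis(tert-butyldimethylsilyloxy)phenyl]ethyl} 1-methyl (2E,3S)-3-[(E)-1,1-diethoxybut-2-en-2-yl]-2-(hydroxymethylidene)pentanedioate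
Conditions: PPh3 (1.1 equiv), DIAD (1.1 equiv), THF, 0 °C, betaine preformed
Reagents that add atoms: none
Why: Mitsunobu esterification, in which the carboxylic acid, the strongest acid present, protonates the betaine and its carboxylate displaces the alkoxyphosphonium ion of the primary alcohol, so the acid itself is never activated toward the neighbouring enol, and the neutral medium preserves acetal, enol and aryl silyl ethers.

**Step 11**
Reactants: 17 the acetal enol diester
Product: 18 5-{2-[3,4-bis(tert-butyldimethylsilyloxy)phenyl]ethyl} 1-methyl (2E,3S)-2-(hydroxymethylidene)-3-[(E)-1-oxobut-2-en-2-yl]pentanedioate (open enol-enal)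
Conditions: oxalic acid (0.5 equiv), THF/H2O 4:1, 0 °C; extraction with Et2O, no chromatography
Reagents that add atoms: water, O
Why: Acid-catalysed acetal hydrolysis, in which the allylic diethyl acetal ionises to a conjugated oxocarbenium ion and falls to a weak acid at 0 °C while esters and aryl silyl ethers are inert, the ethanol leaves with the aqueous phase so that it cannot form acetals in step 12, and any material that closes early is simply carried into step 12.

**Step 12**
Reactants: 18 open enol-enal
Product: 20 methyl (2S,3S,4S)-4-(2-{2-[3,4-bis(tert-butyldimethylsilyloxy)phenyl]ethoxy}-2-oxoethyl)-3-formyl-2-methyl-3,4-dihydro-2H-pyran-5-carboxylate, via C3 enol 19 (not isolated)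
Conditions: CSA (10 mol %), CH2Cl2 (0.02 M), rt to 35 °C, until the isomer ratio no longer changes; aq NaHCO3
Reagents that add atoms: none
Why: The acid protonates the enal carbonyl, the 2-formylacetate enol (its E and Z forms interchange through the aldehyde tautomer) turns about C4–C5 until its oxygen reaches C2, O1–C2 forms, and the C3 enol tautomerises to the aldehyde; this is an intramolecular oxa-Michael addition of a 1,3-dicarbonyl enol to an enal, a known reaction type and the way secoiridoid aglycones are thought to reorganise once the sugar is gone. The single ring closes in the 6-endo-trig mode, because the attacked C2=C3 bond lies inside the new six-membered ring. Addition and tautomerisation are both reversible under the acid, so C2 and C3 are set by product stability and not by the face attacked first: A(1,2) strain against the C5 ester puts the C4 arm pseudoaxial, the C2 methyl then takes the equatorial site on the opposite face because the axial site would be syn-axial to the arm (2S), and the C3 formyl sits axial and anti to the arm, gauche only to the methyl and without a syn-axial partner at O1 or at sp2 C5 (3S). The selectivity needed is 1,4 over 1,2 and O over C: attack of the same oxygen on the formyl carbon (6-exo-trig lactol formation) is also within reach, but it is reversible and gains less than exchanging the C2=C3 π bond for C–O and C–H σ bonds, so it should drain into the aldehyde, whereas attack through C5 on C2 would need a cyclobutane. C4 is safe because it is β to every carbonyl group and carries no acidified hydrogen, and it could be lost only by retro-Michael cleavage of C4–C5 from the arm ester enolate, which needs strong base. Dilution and the absence of alcohols keep intermolecular aldol and acetal formation down.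

**Step 13**
Reactants: 20 C3-formyl dihydropyran
Product: 21 methyl (2S,3R,4S)-4-(2-{2-[3,4-bis(tert-butyldimethylsilyloxy)phenyl]ethoxy}-2-oxoethyl)-3-(hydroxymethyl)-2-methyl-3,4-dihydro-2H-pyran-5-carboxylate
Conditions: NaBH4 (1.0 equiv), MeOH/THF 1:1, −40 °C; AcOH at −40 °C
Reagents that add atoms: none
Why: Chemoselective borohydride reduction of the aldehyde, in which esters and the push-pull β-alkoxyacrylate are inert at −40 °C, hydride transfer outruns enolisation so C3 is not scrambled and the ring does not reopen, the cold acidic quench prevents the new alkoxide from lactonising onto the arm ester, and the C3 descriptor changes to R only because CH2OH ranks below C2.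

**Step 14**
Reactants: 21 bis-silylated target
Product: 22 methyl (2S,3R,4S)-4-{2-[2-(3,4-dihydroxyphenyl)ethoxy]-2-oxoethyl}-3-(hydroxymethyl)-2-methyl-3,4-dihydro-2H-pyran-5-carboxylate (target)
Conditions: Et3N·3HF (6 equiv), THF, 0 °C to rt, argon
Reagents that add atoms: none
Why: Fluoride-mediated desilylation, in which the mildly acidic HF–amine reagent cleaves both aryl Si–O bonds without the basic conditions that would oxidise the catechol, attack the β-alkoxyacrylate or let the C3 CH2OH lactonise onto the arm ester, and no stereocentre is at risk.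

**Compound list**
1 | (E)-crotonaldehyde | C/C=C/C=O | starting material
2 | 2,3-dibromobutanal (not isolated) | CC(Br)C(Br)C=O | intermediate
3 | (Z)-2-bromobut-2-enal | C/C=C(\Br)C=O | intermediate
4 | (Z)-2-bromo-1,1-diethoxybut-2-ene | C/C=C(\Br)C(OCC)OCC | intermediate
5 | (E)-(1,1-diethoxybut-2-en-2-yl)lithium (not isolated) | C/C=C(\[Li])C(OCC)OCC | intermediate
6 | 2-[(E)-1,1-diethoxybut-2-en-2-yl]-4,4,5,5-tetramethyl-1,3,2-dioxaborolane | C/C=C(\B1OC(C)(C)C(C)(C)O1)C(OCC)OCC | intermediate
7 | 5,6-dihydro-2H-pyran-2-one | O=C1C=CCCO1 | starting material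
8 | (4R)-4-[(E)-1,1-diethoxybut-2-en-2-yl]oxan-2-one | O=C1C[C@@H](CCO1)/C(=C\C)C(OCC)OCC | intermediate
9 | methyl (3R)-3-[(E)-1,1-diethoxybut-2-en-2-yl]-5-hydroxypentanoate | COC(=O)C[C@@H](CCO)/C(=C\C)C(OCC)OCC | intermediate
10 | methyl (3R)-3-[(E)-1,1-diethoxybut-2-en-2-yl]-5-oxopentanoate (not isolated) | COC(=O)C[C@@H](CC=O)/C(=C\C)C(OCC)OCC | intermediate
11 | (3R)-3-[(E)-1,1-diethoxybut-2-en-2-yl]-5-methoxy-5-oxopentanoic acid | COC(=O)C[C@@H](CC(=O)O)/C(=C\C)C(OCC)OCC | intermediate
12 | dilithium ester enolate carboxylate of 11 (not isolated) | [Li+].[Li+].COC([O-])=C[C@@H](CC(=O)[O-])/C(=C\C)C(OCC)OCC | intermediate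
13 | (3S,4E)-3-[(E)-1,1-diethoxybut-2-en-2-yl]-4-(hydroxymethylidene)-5-methoxy-5-oxopentanoic acid | COC(=O)/C(=C/O)[C@@H](CC(=O)O)/C(=C\C)C(OCC)OCC | intermediate
14 | hydroxytyrosol | OCCc1ccc(O)c(O)c1 | starting material
15 | tris-TBS ether of hydroxytyrosol | CC(C)(C)[Si](C)(C)OCCc1ccc(O[Si](C)(C)C(C)(C)C)c(O[Si](C)(C)C(C)(C)C)c1 | intermediate
16 | 2-[3,4-bis(tert-butyldimethylsilyloxy)phenyl]ethanol | OCCc1ccc(O[Si](C)(C)C(C)(C)C)c(O[Si](C)(C)C(C)(C)C)c1 | intermediate
17 | acetal enol diester, (2E,3S) | COC(=O)/C(=C/O)[C@@H](CC(=O)OCCc1ccc(O[Si](C)(C)C(C)(C)C)c(O[Si](C)(C)C(C)(C)C)c1)/C(=C\C)C(OCC)OCC | intermediate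
18 | open enol-enal, (2E,3S), E-ethylidene | COC(=O)/C(=C/O)[C@@H](CC(=O)OCCc1ccc(O[Si](C)(C)C(C)(C)C)c(O[Si](C)(C)C(C)(C)C)c1)/C(C=O)=C\C | intermediate
19 | ring-closed C3 enol, (2S,4S) (not isolated) | COC(=O)C1=CO[C@@H](C)C(=CO)[C@@H]1CC(=O)OCCc1ccc(O[Si](C)(C)C(C)(C)C)c(O[Si](C)(C)C(C)(C)C)c1 | intermediate
20 | (2S,3S,4S)-C3-formyl dihydropyran, bis-TBS | COC(=O)C1=CO[C@@H](C)[C@@H](C=O)[C@@H]1CC(=O)OCCc1ccc(O[Si](C)(C)C(C)(C)C)c(O[Si](C)(C)C(C)(C)C)c1 | intermediate
21 | (2S,3R,4S)-C3-hydroxymethyl dihydropyran, bis-TBS | COC(=O)C1=CO[C@@H](C)[C@@H](CO)[C@@H]1CC(=O)OCCc1ccc(O[Si](C)(C)C(C)(C)C)c(O[Si](C)(C)C(C)(C)C)c1 | intermediate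
22 | CNP0204147.2, (2S,3R,4S) | COC(=O)C1=CO[C@@H](C)[C@@H](CO)[C@@H]1CC(=O)OCCc1ccc(O)c(O)c1 | target

**Step count**
Total steps: 14. Longest linear sequence: 12 steps (steps 1–7 and 10–14, from crotonaldehyde).

**Steps most likely to fail**

1. Step 12.
   - Risk: equilibration may stall, so that the methyl group stays on the face reached first. The material may also rest in the lactol manifold or oligomerise under the acid.
   - Fallback: the closure is moved to the free-acid stage, where crystallisation and not only the solution equilibrium selects the isomer. Setting out from 13, dilute H2SO4 in aqueous THF removes the acetal to give the open enol-enal acid (3S)-4-(hydroxymethylidene)-5-methoxy-5-oxo-3-[(E)-1-oxobut-2-en-2-yl]pentanoic acid F1. This closes in the same pot to (2S,3S,4S)-3-formyl-5-(methoxycarbonyl)-2-methyl-3,4-dihydro-2H-pyran-4-acetic acid F2. This compact acid should lend itself to crystallisation, with the mother liquor returned to the acid. Mitsunobu esterification with 16 (PPh3, DIAD) comes back to the route at 20.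

2. Step 4.
   - Risk: transmetalation and insertion of the α-branched alkenylboronate may be slow, so that protodeboronation outruns addition, and facial selectivity may erode if the temperature has to be raised.
   - Fallback: an auxiliary-controlled organocopper addition. Setting out from 4 by way of 5, the lithium reagent is transmetalated with MgBr2·OEt2 and CuBr·SMe2.
     - It is added at −40 °C to (4S)-3-[(E)-5-(tert-butyldimethylsilyloxy)pent-2-enoyl]-4-phenyloxazolidin-2-one F3, made by N-acylation of (S)-4-phenyloxazolidin-2-one with the corresponding enoic acid.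
     - The chelated s-cis imide exposes the face away from the phenyl group and should give the (3R)-adduct imide F4.
     - NaOMe in MeOH/CH2Cl2 at 0 °C exchanges the auxiliary for methoxide to give methyl (3R)-5-(tert-butyldimethylsilyloxy)-3-[(E)-1,1-diethoxybut-2-en-2-yl]pentanoate F5.
     - Bu4NF buffered with AcOH frees the alcohol, coming back to the route at 9.

3. Step 10.
   - Risk: alkylation of the acidic enol oxygen, or amination of C5 by the azodicarboxylate, may compete with ester formation.
   - Fallback: the acid is activated on purpose. Setting out from 13, EDC in CH2Cl2 dehydrates it to the enol lactone methyl (4S)-4-[(E)-1,1-diethoxybut-2-en-2-yl]-2-oxo-3,4-dihydro-2H-pyran-5-carboxylate F6. This activated ester is opened at the lactone carbonyl by 16 under DMAP catalysis (alcoholysis of a 3,4-dihydropyran-2-one), which releases the enol and comes back to the route at 17.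

**Further compounds**
F1 | step 12 | (3S)-4-(hydroxymethylidene)-5-methoxy-5-oxo-3-[(E)-1-oxobut-2-en-2-yl]pentanoic acid | COC(=O)/C(=C/O)[C@@H](CC(=O)O)/C(C=O)=C\C
F2 | step 12 | (2S,3S,4S)-3-formyl-5-(methoxycarbonyl)-2-methyl-3,4-dihydro-2H-pyran-4-acetic acid | COC(=O)C1=CO[C@@H](C)[C@@H](C=O)[C@@H]1CC(=O)O
F3 | step 4 | (4S)-3-[(E)-5-(tert-butyldimethylsilyloxy)pent-2-enoyl]-4-phenyloxazolidin-2-one | O=C1OC[C@H](c2ccccc2)N1C(=O)/C=C/CCO[Si](C)(C)C(C)(C)C
F4 | step 4 | (4S)-3-{(3R)-5-(tert-butyldimethylsilyloxy)-3-[(E)-1,1-diethoxybut-2-en-2-yl]pentanoyl}-4-phenyloxazolidin-2-one | O=C1OC[C@H](c2ccccc2)N1C(=O)C[C@@H](CCO[Si](C)(C)C(C)(C)C)/C(=C\C)C(OCC)OCC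
F5 | step 4 | methyl (3R)-5-(tert-butyldimethylsilyloxy)-3-[(E)-1,1-diethoxybut-2-en-2-yl]pentanoate | COC(=O)C[C@@H](CCO[Si](C)(C)C(C)(C)C)/C(=C\C)C(OCC)OCC
F6 | step 10 | methyl (4S)-4-[(E)-1,1-diethoxybut-2-en-2-yl]-2-oxo-3,4-dihydro-2H-pyran-5-carboxylate | COC(=O)C1=COC(=O)C[C@H]1/C(=C\C)C(OCC)OCC
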